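## Retrosynthetic overview

- The naphthazarin is unmasked last from a 1,4,5,8-tetramethoxynaphthalene. The angelate is put on the tertiary alkoxide just before, and the C–O bond at the ester carbon comes from a C–B bond by stereoretentive oxidation.
- Key disconnection: the bond between naphthalene C-2 and cyclobutane C-1′. It is made by 1,2-migration of the aryl group from boron to carbon in a boronate complex, in the same event that enlarges a cyclopropane to the cyclobutane.
- Enabling feature: in the cyclobutane, the quaternary carbon C-1′ (bearing O and aryl) sits directly beside the gem-dimethyl carbon C-2′. This C-1′/C-2′ edge is the image of a 1-boryl-1-isopropenylcyclopropane after protonation (isopropenyl → CMe2 cation → C-2′; C–B → C–O).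
- Precursors: the aryllithium from 2-bromo-1,4,5,8-tetramethoxynaphthalene, and the threo-1,2-dicyclohexylethanediol ester of [1-(prop-1-en-2-yl)cyclopropyl]boronic acid, made in two steps from 1-(1-chlorocyclopropyl)ethanone.
- Ring order: naphthalene and cyclopropane are bought; the cyclobutane forms in step 4; the quinone/hydroquinone rings are unveiled in step 7.

Key step: step 4

Remark 1: the sense of induction by the boron-bound diol cannot be predicted with certainty; the diol enantiomer is chosen to deliver the (S)-configured boronic ester of step 4, both enantiomers being equally available.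
Remark 2: 1,4,5,8-tetramethoxynaphthalene is taken as a catalogue compound; the target is one tautomer of a naphthazarin, whose tautomers interconvert rapidly, so it does not matter which ring carries the quinone carbonyls at the moment of unmasking.

## Route

Step 1
Reactants: 1 1,4,5,8-tetramethoxynaphthalene
Product: 2 2-bromo-1,4,5,8-tetramethoxynaphthalene
Conditions: NBS (1.0 equiv), CH2Cl2, 0 °C → rt
Reagents that add atoms: N-bromosuccinimide O=C1CCC(=O)N1Br
Why: Electrophilic aromatic bromination of an electron-rich arene; the four ring C–H positions of 1 are equivalent by symmetry, so one equivalent of NBS should give a single monobromide.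

Step 2
Reactants: 3 1-(1-chlorocyclopropyl)ethan-1-one
Product: 4 1-chloro-1-(prop-1-en-2-yl)cyclopropane
Conditions: Ph3PCH3Br, KOtBu, Et2O, 0 °C → rt; distilled
Reagents that add atoms: methylenetriphenylphosphorane (made in the flask from methyltriphenylphosphonium bromide and KOtBu) C=P(c1ccccc1)(c1ccccc1)c1ccccc1
Why: Wittig methylenation of a methyl ketone; the tertiary cyclopropyl chloride can be neither displaced nor eliminated by the ylide, and the volatile product is separated from triphenylphosphine oxide by distillation.

Step 3
Reactants: 4 1-chloro-1-(prop-1-en-2-yl)cyclopropane; 5 threo-1,2-dicyclohexylethane-1,2-diol (the enantiomer that gives (1S)-12 in step 4, chosen by trial)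
Product: 8 trans-4,5-dicyclohexyl-2-[1-(prop-1-en-2-yl)cyclopropyl]-1,3,2-dioxaborolane, via cyclopropyllithium 6 (not isolated), via boronic acid 7 (not isolated)
Conditions: lithium 4,4′-di-tert-butylbiphenylide (2.2 equiv), THF, −78 °C; B(OMe)3, −78 °C → rt; 1 M HCl to pH 5, 0 °C; crude 7, 5, MgSO4, Et2O, rt
Reagents that add atoms: trimethyl borate COB(OC)OC
Why: Reductive lithiation of a tertiary alkyl chloride by an arene radical anion, borate trapping and diol esterification; the 1-alkenylcyclopropyl anion stays localised on the ring carbon (its allylic alternative would be an alkylidenecyclopropane), so boron enters at the ring carbon, and the two stereocentres of the auxiliary are bought in.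

Step 4
Reactants: 2 2-bromo-1,4,5,8-tetramethoxynaphthalene; 8 trans-4,5-dicyclohexyl-2-[1-(prop-1-en-2-yl)cyclopropyl]-1,3,2-dioxaborolane
Product: 12 trans-4,5-dicyclohexyl-2-[(1S)-2,2-dimethyl-1-(1,4,5,8-tetramethoxynaphthalen-2-yl)cyclobutyl]-1,3,2-dioxaborolane, via aryllithium 9 (not isolated), via lithium boronate complex 10 (not isolated), via zwitterionic cyclopropylcarbinyl cation 11 (not isolated)
Conditions: 2, t-BuLi (2.0 equiv), THF, −78 °C; 8, −78 → 0 °C; 2,6-lutidinium triflate (1.2 equiv), THF/MeCN, −40 °C → rt
Reagents that add atoms: none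
Why: Proposed new method: aryllithium 9 adds to boron of 8 to give ate complex 10, whose terminal =CH2 (the γ-carbon of an allyl-type boronate, its most nucleophilic and least hindered site) is protonated to the tertiary cyclopropylcarbinyl cation 11; a ring C–C bond then shifts to the cationic carbon while the naphthyl group migrates from boron to the ring carbon anti to the departing bond, so that the aryl–C bond, the four-membered ring, the fully substituted boron-bearing carbon and the gem-dimethyl carbon arise in one event. The closest known reaction type is the electrophile-triggered, ring-expansion-induced 1,2-metalate rearrangement of 1-vinylcyclopropyl boronate complexes, known with achiral diol esters and with carbon or heteroatom electrophiles; new here are the proton as trigger and the chiral diol on boron, the latter modelled on diol-controlled Matteson homologation, in which the auxiliary likewise decides which of two equivalent groups on the boron-bearing carbon lies anti to the migrating group. The cyclobutane is not closed end to end but formed by cyclopropylcarbinyl-to-cyclobutyl ring enlargement (1,2-shift of a ring carbon, three- to four-membered). The one new stereocentre is set by the choice between the two enantiotopic CH2 groups of the cyclopropane, which the C2-symmetric diol makes diastereotopic, coupled with the stereospecific anti migration; as the auxiliary stays on boron, the two possible products are diastereomers and a minor one can be removed from 12 by chromatography or crystallisation. The step needs protonation at the alkene and not at the aryl ipso carbon (a hindered, weak pyridinium acid is used and the ipso carbon is shielded by the ortho methoxy group and the quaternary boron), ring enlargement and not loss of boron (that path would give a strained alkylidenecyclopropane), and migration of the aryl group only (the other two ligands on boron are the diol oxygens).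

Step 5
Reactants: 12 trans-4,5-dicyclohexyl-2-[(1S)-2,2-dimethyl-1-(1,4,5,8-tetramethoxynaphthalen-2-yl)cyclobutyl]-1,3,2-dioxaborolane
Product: 13 (1R)-2,2-dimethyl-1-(1,4,5,8-tetramethoxynaphthalen-2-yl)cyclobutan-1-ol
Conditions: 30% H2O2, 2 M NaOH, THF, 0 °C → rt
Reagents that add atoms: hydrogen peroxide OO
Why: Alkaline peroxide oxidation of a boronic ester, in which carbon migrates from boron to oxygen with retention, so the (S)-boronic ester gives the (R)-alcohol (the descriptor changes only because oxygen outranks the carbon substituents and boron does not); the electron-rich arene is inert to alkaline peroxide and diol 5 is released for re-use.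

Step 6
Reactants: 13 (1R)-2,2-dimethyl-1-(1,4,5,8-tetramethoxynaphthalen-2-yl)cyclobutan-1-ol; 14 angelic acid, (2Z)-2-methylbut-2-enoic acid
Product: 16 (1R)-2,2-dimethyl-1-(1,4,5,8-tetramethoxynaphthalen-2-yl)cyclobutyl (2Z)-2-methylbut-2-enoate, via lithium alkoxide 15 (not isolated)
Conditions: 14, 2,4,6-trichlorobenzoyl chloride, Et3N, toluene, rt, filtered; 13, LiHMDS, THF, −78 °C, then the mixed anhydride, −78 → 0 °C
Reagents that add atoms: none
Why: Acylation of a preformed lithium tertiary alkoxide by a Yamaguchi-type mixed anhydride, attacked at the angeloyl carbonyl because the trichlorobenzoyl carbonyl is flanked by two ortho chlorines; no nucleophilic catalyst or amine is present at the acylation stage and the temperature is low, which should keep the Z double bond in place, and no bond to the stereocentre is touched.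

Step 7
Reactants: 16 (1R)-2,2-dimethyl-1-(1,4,5,8-tetramethoxynaphthalen-2-yl)cyclobutyl (2Z)-2-methylbut-2-enoate
Product: 18 (1R)-1-(5,8-dihydroxy-1,4-dioxo-1,4-dihydronaphthalen-2-yl)-2,2-dimethylcyclobutyl (2Z)-2-methylbut-2-enoate, via naphthalene-1,4,5,8-tetrone 17 (not isolated)
Conditions: AgO (excess), 6 M HNO3, 1,4-dioxane, 0 °C → rt, short contact; then aq. Na2S2O4, EtOAc, air
Reagents that add atoms: water O
Why: Oxidative demethylation of both p-dimethoxy rings by argentic oxide (aryl–oxygen cleavage with water as the oxygen source) to the diquinone, then two-electron reduction by dithionite to the naphthazarin; oxidising both rings removes the question of which ring reacts first, the quinone level deactivates the tertiary benzylic-type ester towards ionisation, and the stereocentre is not involved.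

## Compound list

1 | 1,4,5,8-tetramethoxynaphthalene | COc1ccc(OC)c2c(OC)ccc(OC)c12 | starting material
2 | 2-bromo-1,4,5,8-tetramethoxynaphthalene | COc1cc(Br)c(OC)c2c(OC)ccc(OC)c12 | intermediate
3 | 1-(1-chlorocyclopropyl)ethan-1-one | CC(=O)C1(Cl)CC1 | starting material
4 | 1-chloro-1-(prop-1-en-2-yl)cyclopropane | CC(=C)C1(Cl)CC1 | intermediate
5 | threo-1,2-dicyclohexylethane-1,2-diol (one enantiomer; the SMILES of 5, 8 and 10–12 omit the configuration of the diol) | OC(C1CCCCC1)C(O)C1CCCCC1 | starting material
6 | [1-(prop-1-en-2-yl)cyclopropyl]lithium | [Li]C1(C(C)=C)CC1 | intermediate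
7 | [1-(prop-1-en-2-yl)cyclopropyl]boronic acid | OB(O)C1(C(C)=C)CC1 | intermediate
8 | trans-4,5-dicyclohexyl-2-[1-(prop-1-en-2-yl)cyclopropyl]-1,3,2-dioxaborolane | CC(=C)C1(CC1)B1OC(C2CCCCC2)C(C2CCCCC2)O1 | intermediate
9 | (1,4,5,8-tetramethoxynaphthalen-2-yl)lithium | [Li]c1cc(OC)c2c(OC)ccc(OC)c2c1OC | intermediate
10 | lithium trans-4,5-dicyclohexyl-2-[1-(prop-1-en-2-yl)cyclopropyl]-2-(1,4,5,8-tetramethoxynaphthalen-2-yl)-1,3,2-dioxaborolan-2-uide | [Li+].CC(=C)C1(CC1)[B-]1(c2cc(OC)c3c(OC)ccc(OC)c3c2OC)OC(C2CCCCC2)C(C2CCCCC2)O1 | intermediate
11 | zwitterion of 10 protonated at the alkene CH2 (2-propyl cation on the cyclopropane carbon that bears the borate) | C[C+](C)C1(CC1)[B-]1(c2cc(OC)c3c(OC)ccc(OC)c3c2OC)OC(C2CCCCC2)C(C2CCCCC2)O1 | intermediate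
12 | trans-4,5-dicyclohexyl-2-[(1S)-2,2-dimethyl-1-(1,4,5,8-tetramethoxynaphthalen-2-yl)cyclobutyl]-1,3,2-dioxaborolane | O1C(C3CCCCC3)C(C3CCCCC3)OB1[C@]2(c3cc(OC)c4c(OC)ccc(OC)c4c3OC)CCC2(C)C | intermediate
13 | (1R)-2,2-dimethyl-1-(1,4,5,8-tetramethoxynaphthalen-2-yl)cyclobutan-1-ol | O[C@]1(c2cc(OC)c3c(OC)ccc(OC)c3c2OC)CCC1(C)C | intermediate
14 | angelic acid, (2Z)-2-methylbut-2-enoic acid | C/C=C(/C)C(=O)O | starting material
15 | lithium (1R)-2,2-dimethyl-1-(1,4,5,8-tetramethoxynaphthalen-2-yl)cyclobutan-1-olate | [Li+].[O-][C@]1(c2cc(OC)c3c(OC)ccc(OC)c3c2OC)CCC1(C)C | intermediate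
16 | (1R)-2,2-dimethyl-1-(1,4,5,8-tetramethoxynaphthalen-2-yl)cyclobutyl (2Z)-2-methylbut-2-enoate | C/C=C(/C)C(=O)O[C@]1(c2cc(OC)c3c(OC)ccc(OC)c3c2OC)CCC1(C)C | intermediate
17 | (1R)-2,2-dimethyl-1-(1,4,5,8-tetraoxo-1,4,5,8-tetrahydronaphthalen-2-yl)cyclobutyl (2Z)-2-methylbut-2-enoate | C/C=C(/C)C(=O)O[C@]1(C2=CC(=O)C3=C(C2=O)C(=O)C=CC3=O)CCC1(C)C | intermediate
18 | (1R)-1-(5,8-dihydroxy-1,4-dioxo-1,4-dihydronaphthalen-2-yl)-2,2-dimethylcyclobutyl (2Z)-2-methylbut-2-enoate | C/C=C(/C)C(=O)O[C@]1(C2=CC(=O)c3c(O)ccc(O)c3C2=O)CCC1(C)C | target

## Summary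

Total step count: 7. Longest linear sequence: 6 steps (3 → 4 → 8 → 12 → 13 → 16 → 18; steps 2 to 7).

Steps most likely to fail

1. Step 4 (proposed new method). The diol may discriminate only weakly between the two enantiotopic ring bonds; the proton may also attack the aryl ipso carbon (protodeboronation), or the cation may lose boron instead of enlarging the ring. Fallback with known chemistry, setting out from bromide 2: aryllithium 9 is generated as in step 4 and added to commercial 2,2-dimethylcyclobutanone (THF, −78 °C). This should give racemic 2,2-dimethyl-1-(1,4,5,8-tetramethoxynaphthalen-2-yl)cyclobutan-1-ol F1. Preparative chromatography on a chiral stationary phase separates the enantiomers, and the (R)-alcohol is compound 13, where the route is rejoined before step 6.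

2. Step 6. Acyl transfer to the hindered tertiary alkoxide may be slow, leaving time for Z → E isomerisation or deconjugation of the angeloyl donor. Fallback setting out from alcohol 13 (as alkoxide 15): acylation with 2-[bis(2,2,2-trifluoroethoxy)phosphoryl]propanoyl chloride, a small and highly electrophilic acyl donor. This gives (1R)-2,2-dimethyl-1-(1,4,5,8-tetramethoxynaphthalen-2-yl)cyclobutyl 2-[bis(2,2,2-trifluoroethoxy)phosphoryl]propanoate F2, a mixture of epimers at the phosphorus-bearing carbon. Still–Gennari olefination with acetaldehyde (KHMDS, 18-crown-6, THF, −78 °C) then builds the Z-trisubstituted enoate on the ester already in place and comes back to the route at 16.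

3. Step 7. The diquinone may be over-oxidised or lost to hydrolysis, or the tertiary ester may ionise in nitric acid before its ring is oxidised. Fallback setting out from 16: CAN (MeCN–H2O, 0 °C) oxidises one ring only. It should give (1R)-1-(1,4-dimethoxy-5,8-dioxo-5,8-dihydronaphthalen-2-yl)-2,2-dimethylcyclobutyl (2Z)-2-methylbut-2-enoate F3 (quinone in the unsubstituted ring), possibly with the regioisomeric (1R)-1-(5,8-dimethoxy-1,4-dioxo-1,4-dihydronaphthalen-2-yl)-2,2-dimethylcyclobutyl (2Z)-2-methylbut-2-enoate F4. Both are demethylated at the two peri-methoxy groups by BCl3 (CH2Cl2, −78 °C, chelation to the quinone carbonyls). Both converge on 18, because the naphthazarin tautomers interconvert.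

Further compounds
F1 | step 4 | racemic 2,2-dimethyl-1-(1,4,5,8-tetramethoxynaphthalen-2-yl)cyclobutan-1-ol | OC1(c2cc(OC)c3c(OC)ccc(OC)c3c2OC)CCC1(C)C
F2 | step 6 | (1R)-2,2-dimethyl-1-(1,4,5,8-tetramethoxynaphthalen-2-yl)cyclobutyl 2-[bis(2,2,2-trifluoroethoxy)phosphoryl]propanoate | CC(C(=O)O[C@]1(c2cc(OC)c3c(OC)ccc(OC)c3c2OC)CCC1(C)C)P(=O)(OCC(F)(F)F)OCC(F)(F)F
F3 | step 7 | (1R)-1-(1,4-dimethoxy-5,8-dioxo-5,8-dihydronaphthalen-2-yl)-2,2-dimethylcyclobutyl (2Z)-2-methylbut-2-enoate | C/C=C(/C)C(=O)O[C@]1(c2cc(OC)c3C(=O)C=CC(=O)c3c2OC)CCC1(C)C
F4 | step 7 | (1R)-1-(5,8-dimethoxy-1,4-dioxo-1,4-dihydronaphthalen-2-yl)-2,2-dimethylcyclobutyl (2Z)-2-methylbut-2-enoate | C/C=C(/C)C(=O)O[C@]1(C2=CC(=O)c3c(OC)ccc(OC)c3C2=O)CCC1(C)C
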